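**Plan**

- Retrosynthetic cuts, in order: the Ar–CHO bond; the two O–benzyl bonds; the ArC(=O)–CH2CH(CH3)2 bond; then, in the key event, the O–C2 and C1–C7 bonds of the bornane; then the O–C and ArCH2–C bonds of a pinane-fused chroman; last the ArCH2–N and Ar–CHO bonds of the quinone methide precursor.
- Forward ring order: the benzene ring is bought; the dihydropyran ring arises by hetero-Diels–Alder reaction of an o-quinone methide with (+)-α-pinene; one acid-induced event then enlarges the pyran to the oxepine (six to seven atoms) while the cyclobutane of the pinane opens to the bicyclo[2.2.1]heptane.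
- Enabling feature: the ether oxygen sits on bornane C2, next to the methyl-bearing bridgehead C1 that carries the C7 gem-dimethyl bridge, and O (C2) and ArCH2 (C6) are both endo. This O–C2–C1(CH3)–C7(CH3)2 array is the product pattern of a 2-pinanyl to 2-bornyl Wagner–Meerwein shift; moving C7 back to C2 and O back to C1 gives a tertiary ether in a six-membered ring.
- Stereochemistry: all four stereocenters come from (1R,5R)-(+)-α-pinene. The cycloaddition adds O and CH2 cis, anti to the gem-dimethyl bridge; the shift inverts both migration termini; the other bridgehead and the CH2-bearing carbon are untouched.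
- Helpers: two benzyl ethers block the second ortho oxygen (one regioisomer in cycloaddition and re-closure); the para-formyl group activates the ether as a vinylogous ester and later becomes the isovaleryl group.

Key step: step 4

Remark: pinane numbering (C2 bears CH3, C6 is the C(CH3)2 bridge, C7 the CH2 bridge) and bornane numbering (C1 bears CH3, C7 is C(CH3)2) are used. 3,5-Bis(benzyloxy)phenol and (1R,5R)-(+)-α-pinene of high enantiomeric purity are assumed to be purchasable; the enantiomeric purity of the target follows that of the pinene.

**Route**

Step 1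
Reactants: 1 3,5-bis(benzyloxy)phenol
Product: 3 2,6-bis(benzyloxy)-4-hydroxybenzaldehyde, via aryl iminium chloride 2 (not isolated)
Conditions: POCl3, DMF, MeCN, 0 °C to rt; then H2O, 50 °C
Reagents that add atoms: N,N-dimethylformamide CN(C)C=O; water O
Why: Vilsmeier–Haack formylation; 3,5-dialkoxyphenols are attacked mainly para to the hydroxyl group, between the two ethers, and the chelated ortho isomer is removed at this stage.

Step 2
Reactants: 3 2,6-bis(benzyloxy)-4-hydroxybenzaldehyde
Product: 4 2,6-bis(benzyloxy)-3-[(dimethylamino)methyl]-4-hydroxybenzaldehyde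
Conditions: CH2=NMe2+ I− (1.0 equiv), MeCN, rt to 50 °C; aq NaHCO3
Reagents that add atoms: N,N-dimethylmethyleneiminium iodide (Eschenmoser's salt) C=[N+](C)C.[I-]
Why: Mannich aminomethylation at one of the two equivalent positions ortho to the hydroxyl group (the only ring C–H bonds left); the mono-adduct forms as its hydroiodide, whose ammonium group should deactivate the ring against a second substitution.

Step 3
Reactants: 4 2,6-bis(benzyloxy)-3-[(dimethylamino)methyl]-4-hydroxybenzaldehyde; 5 (1R,5R)-(+)-α-pinene
Product: 8 pinane-fused 5,7-bis(benzyloxy)chroman-6-carbaldehyde, via benzyltrimethylammonium iodide 6 (not isolated), via o-quinone methide 7 (not isolated)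
Conditions: MeI, MeCN, rt, volatiles removed; then 5 (10 equiv), i-Pr2NEt, 1,4-dioxane, 100 °C
Reagents that add atoms: none
Why: N-methylation gives the ammonium salt 6, base-induced 1,4-elimination of trimethylamine gives the o-quinone methide 7, and its inverse-electron-demand hetero-Diels–Alder reaction with the trisubstituted alkene of 5 should join oxygen to the tertiary C2 and CH2 to C3 suprafacially from the face opposite to the gem-dimethyl bridge, which sets both new stereocenters (cis fusion) from the pinene bridgeheads; only one ring oxygen is free, so only one regioisomer can form.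

Step 4
Reactants: 8 pinane-fused 5,7-bis(benzyloxy)chroman-6-carbaldehyde
Product: 9 bornane-fused 6,8-bis(benzyloxy)-2,3,4,5-tetrahydro-1-benzoxepine-7-carbaldehyde
Conditions: (CF3SO2)2NH (5 mol %), CH2Cl2, −40 to 0 °C; Et3N quench
Reagents that add atoms: none
Why: Proposed new method: protonation of the para-formyl group turns the tertiary aryl ether of 8 into a protonated vinylogous ester, so the C2–O bond (pinane numbering) ionises by unimolecular alkyl–oxygen cleavage with participation of the antiperiplanar C1–C6 bond; the gem-dimethyl carbon moves from C1 to C2 and the same phenolic oxygen, kept beside the cation by its CH2 tether, closes on the former C1, so the pyran gains one carbon and the cyclobutane opens to the bornane in one event. The closest known reaction types are the Wagner–Meerwein conversion of pinene hydrochloride into bornyl chloride with ion-pair return and the acidolysis of tertiary alkyl aryl ethers; the tethered, ring-expanding 1,2-exchange of oxygen and carbon on a pinane-fused chroman is the untested part. The oxepine closes by attack of oxygen on the far carbon of the sigma-bridged cation (7-endo opening of the bridge; the 6-exo return only regenerates 8), and the bicyclo[2.2.1]heptane forms by the 1,2-alkyl shift itself. The quaternary bornane C1 is set by entry of the migrating carbon anti to the leaving oxygen (inversion at pinane C2), and the C2–O center by capture anti to the migrated bridge, which is the endo face and the only face the tether can reach (inversion at pinane C1). The step needs migration of the gem-dimethyl bridge and not of the CH2 bridge (bornane, not fenchane), secured by the anti-to-bridge geometry from step 3; capture instead of cyclobutane fragmentation or elimination, favoured by a non-nucleophilic counter-ion, low temperature and an aprotic solvent; and re-closure through the original oxygen only, secured by benzylation of the other ortho oxygen. Relief of cyclobutane strain and the slow, unassisted ionisation of an endo bornyl ether should make 9 the sink.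

Step 5
Reactants: 9 bornane-fused 6,8-bis(benzyloxy)-2,3,4,5-tetrahydro-1-benzoxepine-7-carbaldehyde
Product: 10 secondary benzylic alcohol (1-aryl-3-methylbutan-1-ol)
Conditions: i-BuMgBr, CeCl3, THF, −78 to 0 °C; then H2O
Reagents that add atoms: isobutylmagnesium bromide CC(C)C[Mg]Br
Why: 1,2-addition of the organocerium reagent from i-BuMgBr and CeCl3 to the hindered aldehyde (cerium suppresses β-hydride reduction); the carbinol center forms as a mixture of epimers that is erased in step 6.

Step 6
Reactants: 10 secondary benzylic alcohol (1-aryl-3-methylbutan-1-ol)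
Product: 11 aryl isobutyl ketone (dibenzyl ether)
Conditions: Dess–Martin periodinane, pyridine, CH2Cl2, 0 °C to rt
Reagents that add atoms: none
Why: Dess–Martin oxidation of the benzylic alcohol under buffered, non-acidic conditions that should leave the benzyl ethers and the bornyl aryl ether untouched.

Step 7
Reactants: 11 aryl isobutyl ketone (dibenzyl ether)
Product: 12 6,8-dihydroxy-7-(3-methylbutanoyl) benzoxepine (target without the formyl group)
Conditions: H2 (1 atm), Pd/C, EtOAc, rt
Reagents that add atoms: none
Why: hydrogenolysis of the two benzyl ethers; the bornyl aryl ether is not benzylic on its alkyl side, and the hindered aryl ketone, chelated once the phenols are free, should not be reduced.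

Step 8
Reactants: 12 6,8-dihydroxy-7-(3-methylbutanoyl) benzoxepine (target without the formyl group)
Product: 14 target CNP0246493.1, via aryl iminium chloride 13 (not isolated)
Conditions: POCl3, DMF, MeCN, 0 °C to rt; then H2O, 50 °C
Reagents that add atoms: N,N-dimethylformamide CN(C)C=O; water O
Why: Vilsmeier–Haack formylation at the only free ring position, which is ortho to the ether oxygen and to one hydroxyl group and para to the other, so no question of regiochemistry arises.

**Compound list**

1 | 3,5-bis(benzyloxy)phenol | Oc1cc(OCc2ccccc2)cc(OCc2ccccc2)c1 | starting material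
2 | [2,6-bis(benzyloxy)-4-hydroxybenzylidene]dimethyliminium chloride | C[N+](C)=Cc1c(OCc2ccccc2)cc(O)cc1OCc1ccccc1.[Cl-] | intermediate
3 | 2,6-bis(benzyloxy)-4-hydroxybenzaldehyde | O=Cc1c(OCc2ccccc2)cc(O)cc1OCc1ccccc1 | intermediate
4 | 2,6-bis(benzyloxy)-3-[(dimethylamino)methyl]-4-hydroxybenzaldehyde | O=Cc1c(OCc2ccccc2)cc(O)c(CN(C)C)c1OCc1ccccc1 | intermediate
5 | (1R,5R)-(+)-α-pinene, (1R,5R)-2,6,6-trimethylbicyclo[3.1.1]hept-2-ene | CC1=CC[C@@H]2C[C@H]1C2(C)C | starting material
6 | [2,4-bis(benzyloxy)-3-formyl-6-hydroxybenzyl]trimethylammonium iodide | O=Cc1c(OCc2ccccc2)cc(O)c(C[N+](C)(C)C)c1OCc1ccccc1.[I-] | intermediate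
7 | o-quinone methide, 2,6-bis(benzyloxy)-3-methylidene-4-oxocyclohexa-1,5-diene-1-carbaldehyde | O=CC1=C(OCc2ccccc2)C(=C)C(=O)C=C1OCc1ccccc1 | intermediate
8 | pinane-fused chroman: 5,7-bis(benzyloxy)chroman-6-carbaldehyde with O1 on the methyl-bearing pinane C2 and C4H2 on pinane C3, both on the face opposite to the C(CH3)2 bridge (cis fusion), bridgeheads as in 5 | O=Cc1c(OCc2ccccc2)cc2c(c1OCc1ccccc1)C[C@@H]1C[C@@H]3C[C@@H](C3(C)C)[C@]1(C)O2 | intermediate
9 | bornane-fused benzoxepine: 6,8-bis(benzyloxy)-2,3,4,5-tetrahydro-1-benzoxepine-7-carbaldehyde with O1 endo on bornane C2, the methyl-bearing bridgehead C1 in the ring, and C5H2 endo on bornane C6 | O=Cc1c(OCc2ccccc2)cc2c(c1OCc1ccccc1)C[C@@H]1C[C@@H]3C[C@H](O2)[C@@]1(C)C3(C)C | intermediate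
10 | secondary alcohol: 7-(1-hydroxy-3-methylbutyl) analogue of 9, both epimers at the carbinol carbon | CC(C)CC(O)c1c(OCc2ccccc2)cc2c(c1OCc1ccccc1)C[C@@H]1C[C@@H]3C[C@H](O2)[C@@]1(C)C3(C)C | intermediate
11 | ketone: 7-(3-methylbutanoyl) analogue of 9, dibenzyl ether | CC(C)CC(=O)c1c(OCc2ccccc2)cc2c(c1OCc1ccccc1)C[C@@H]1C[C@@H]3C[C@H](O2)[C@@]1(C)C3(C)C | intermediate
12 | 6,8-dihydroxy-7-(3-methylbutanoyl) bornane-fused benzoxepine (target without the 9-formyl group) | CC(C)CC(=O)c1c(O)cc2c(c1O)C[C@@H]1C[C@@H]3C[C@H](O2)[C@@]1(C)C3(C)C | intermediate
13 | 9-(dimethyliminiomethyl) derivative of 12, chloride | CC(C)CC(=O)c1c(O)c(C=[N+](C)C)c2c(c1O)C[C@@H]1C[C@@H]3C[C@H](O2)[C@@]1(C)C3(C)C.[Cl-] | intermediate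
14 | CNP0246493.1: 6,8-dihydroxy-7-(3-methylbutanoyl) bornane-fused benzoxepine-9-carbaldehyde | CC(C)CC(=O)c1c(O)c(C=O)c2c(c1O)C[C@@H]1C[C@@H]3C[C@H](O2)[C@@]1(C)C3(C)C | target

**Totals and risks**

Total step count: 8. Longest linear sequence: 8 steps (from 1; compound 5 is bought).

Step 4 (Proposed new method). The cation may fragment by cyclobutane opening to monocyclic p-menthane-type ions, or lose a proton, faster than the tethered oxygen closes; the acid may also begin to cleave benzyl ethers. The fallback uses known chemistry and sets out from 8. Dry HCl in CH2Cl2 at −30 °C cleaves the tertiary aryl ether and, as in the classical passage from pinene hydrochloride to bornyl chloride, chloride takes up the rearranged cation to give the ring-opened endo-2-chlorobornane phenol F1. Silver-assisted ionisation of F1 (Ag2O, toluene, 60 °C) then acts on an endo C–Cl bond that is antiperiplanar to C1–C7; the phenoxide, held on the endo face by the CH2 tether, should close the oxepine and return to the route at 9.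

Step 3. The quinone methide may be consumed by self-condensation or by re-addition of trimethylamine faster than the hindered trisubstituted alkene traps it; any bis-aminomethylation in step 2 also lowers the supply. The fallback sets out from 3. Condensation with paraformaldehyde and phenylboronic acid (cat. propionic acid, toluene, reflux with removal of water) gives the ortho-specific, strictly mono-functionalised 2-phenyl-4H-1,3,2-benzodioxaborin F2. Thermolysis of F2 in neat 5 releases the same quinone methide 7 slowly, free of amine and base, and the route is rejoined at 8.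

Step 8. The acid set free may ionise the bornyl aryl ether, or substitution on the acyl-deactivated, hydrogen-bonded ring may stall at O-formylation. The fallback sets out from 11 and moves the formylation ahead of the deprotection. Vilsmeier–Haack reaction on the fully etherified, more electron-rich ring of 11 gives, through the iminium chloride F3, the formylated dibenzyl ether F4. Hydrogenolysis of the two benzyl ethers of F4 (H2, Pd/C, EtOAc) then comes back to the route at 14.

**Further compounds**

F1 | step 4 | ring-opened phenol: 2,6-bis(benzyloxy)-4-hydroxy-3-[(2-endo-chlorobornan-6-endo-yl)methyl]benzaldehyde | O=Cc1c(OCc2ccccc2)cc(O)c(c1OCc1ccccc1)C[C@@H]1C[C@@H]2C[C@H](Cl)[C@@]1(C)C2(C)C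
F2 | step 3 | 5,7-bis(benzyloxy)-2-phenyl-4H-1,3,2-benzodioxaborine-6-carbaldehyde | O=Cc1c(OCc2ccccc2)cc2OB(c3ccccc3)OCc2c1OCc1ccccc1
F3 | step 8 | 9-(dimethyliminiomethyl) derivative of 11, chloride | CC(C)CC(=O)c1c(OCc2ccccc2)c(C=[N+](C)C)c2c(c1OCc1ccccc1)C[C@@H]1C[C@@H]3C[C@H](O2)[C@@]1(C)C3(C)C.[Cl-]
F4 | step 8 | 6,8-bis(benzyloxy)-7-(3-methylbutanoyl) bornane-fused benzoxepine-9-carbaldehyde (dibenzyl ether of 14) | CC(C)CC(=O)c1c(OCc2ccccc2)c(C=O)c2c(c1OCc1ccccc1)C[C@@H]1C[C@@H]3C[C@H](O2)[C@@]1(C)C3(C)C
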